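The data were generated by integration for substances that don't exist, and the scatter is random.

Sunday's flask holds twice the second substrate of Saturday's, 40 mM against 20 mM, with the same 20 mM of starting material and 2 µM of free enzyme. Both were read at 40.0 s, 80.0 s and 120 s.

| setting | Sunday's | Saturday's | flask |
|---|---|---|---|
| starting material | 20 mM | 20 mM | 20 mM |
| second substrate | 40 mM | 20 mM | 40.0 mM |
| free enzyme | 2 µM | 2 µM | 2.0 µM |
| remark | the very flask that is asked about, followed so far | run made earlier |  |

Sunday's run (percent of the starting material charged): time / s: target / % = 10.0: 0; 15.0: 0.9; 25.0: 1.7; 40.0: 1.4; 80.0: 2.6; 120: 4.6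

Saturday's run (percent of the starting material charged): time / min: target / % = 0.667: 0.3; 1.33: 1.9; 2.00: 4.0; 2.50: 4.4; 3.00: 4.7; 4.00: 6.0

(scatter of a reading: 0.5 percentage points)

- apparent order in second substrate when 30% of the starting material are converted (percent change of the rate of making target for one percent more second substrate charged)

Two chemists dispute this. The first holds that the rate follows [second substrate] in proportion, so Sunday's target should stand at twice Saturday's at each shared time. Summed over those times, Saturday's readings give 6.20%, so she expects 12.4%. Sunday's give 8.60%. That gap of 3.8 percentage points is about twice its scatter of 1.9 points: strained, not refuted.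

The second chemist holds that the rate bends over as [second substrate] rises, and made the forecast: doubling “raises the rate only about 1.3-fold”, hence 0.4.

My own reckoning uses the summed ratio of the two runs, which reads 1.39. From it I read 0.472 for the doubling order, the power of [second substrate] that carries one run's target into the other's at equal times.

Then the drift. Taking one second substrate per starting material, starting material is the limiting reagent in Sunday's flask, 20 mM against 40.0 mM, and [second substrate] is 34.0 mM at 30% conversion. A saturating form fitted to my doubling order has its half-rate concentration at 25.3 mM. Reckoned per percent of the charge, that gives 0.502, so I commit to a value above the forecast's. In that form the first chemist's proportion holds where [second substrate] lies far below 25.3 mM. Saturday's 20 mM is below it, but not far.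

    second substrate + loaded enzyme ⇌ second complex (K = 17.4 L mol⁻¹, k = 2.17 × 10⁵ L mol⁻¹ s⁻¹)
    first complex → spent catalyst (k = 0.00752 s⁻¹)
    starting material + free enzyme ⇌ first complex (K = 24.8 L mol⁻¹, k = 3.68 × 10⁵ L mol⁻¹ s⁻¹)
    first complex → loaded enzyme + first product (k = 29.8 s⁻¹)
    second complex → free enzyme + target (k = 17.6 s⁻¹)

The simulation gives 0.40, so the forecast held and the second chemist wins; my 0.502 and the doubling order of 0.472 both stand above it. In Sunday's flask that order belongs to the moment 24.7 min into the run, when target forms at 0.103 mM min⁻¹. Now use the doubling order on the other flask: Sunday's flask holds 5.71% target at 2.50 min, and dividing by two raised to 0.472 gives 4.12% for Saturday's flask. Saturday's reading at 2.50 min is 4.4%.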